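**Assumptions (one line each)**
- Genipin (1) is commercially available (or is made from geniposide by β-glucosidase hydrolysis).
- TBSCl silylates the primary C10–OH of genipin faster than the hemiacetal OH.
- Acylation of the C1 lactol gives mainly the natural 1S acylal (pseudo-axial, anomeric-effect-favoured), and the minor anomer can be separated.
- Reagents that only deliver H or remove a silyl group are listed as "none".
- Iridoid numbering is used throughout: C1 is the acetal carbon, C4 carries C11, C8 carries C10, and C5 and C9 are the ring-fusion carbons.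

**Retrosynthesis**
1. Target 9 comes from 8 by removing the C10 TBS group. The three esters (C11 and C1 isovalerate, C7 acetate) are put on in the order 1,11 then 7 from tetraol 6.
2. Tetraol 6 comes from DIBAL reduction of ester 5, which removes the C1 and C7 acetates in the same step.
3. The C7β-OAc/C8α-OH trans pair in 5 comes from acetate opening at C7 of the α-epoxide 4. Epoxide 4 comes from trans-bromohydrin 3, which is made by convex-face bromonium formation followed by anti opening with water at C8.
4. Alkene 2 is protected genipin. Genipin already carries both cis-fused rings and the C1, C5 and C9 stereocentres, so no ring is built. The only new stereocentres are C7 and C8, and the only transient ring is the epoxide.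

---

**Step 1**
Reactants: 1, genipin
Product: 2, methyl (1S,4aS,7aS)-1-acetoxy-7-(tert-butyldimethylsilyloxymethyl)-1,4a,5,7a-tetrahydrocyclopenta[c]pyran-4-carboxylate
Conditions: TBSCl, imidazole, DMF, 0 °C, 2 h; then Ac₂O, DMAP, Et₃N, 0 °C → rt (one pot)
Reagents that add atoms: TBSCl, C[Si](C)(C)C(C)(C)Cl; Ac₂O, CC(=O)OC(C)=O
Why: Silylation of the primary allylic OH followed by acetylation of the lactol OH (protecting-group installation) protects C10, which must stay differentiated from C11, and masks the lactol against NBS oxidation and base ring-opening. No stereocentre is created, and any C1 anomer mixture is erased at step 5.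

**Step 2**
Reactants: 2
Product: 3, the trans-bromohydrin with 7β-Br, 8α-OH, 10-OTBS and 1-OAc
Conditions: NBS, THF/H₂O 4:1, 0 °C, dark, 1 h
Reagents that add atoms: NBS, BrN1C(=O)CCC1=O; water, O
Why: Bromohydrin formation proceeds through a bromonium ion on the convex β face (the face bearing H5 and H9). Water then opens it anti at the more substituted C8 (Markovnikov) from the concave α face, setting 7β-Br and 8α-OH, with C10 pushed to β. The C3=C4 enol ether is deactivated by the C4 ester, so the cyclopentene reacts.

**Step 3**
Reactants: 3
Product: 4, the 7α,8α-epoxide (C10 β)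
Conditions: NaH, THF, 0 °C, 30 min
Reagents that add atoms: none
Why: Intramolecular Williamson (3-exo-tet) closure: the 8α-alkoxide is anti-periplanar to the 7β-Br and displaces it with inversion at C7. This gives the concave-face α-epoxide that direct peracid epoxidation would not give.

**Step 4**
Reactants: 4
Product: 5, with 7β-OAc, 8α-OH, 10-OTBS, 1-OAc and the C4 methyl ester
Conditions: Bu₄N⁺AcO⁻ (5 equiv), MeCN, 80 °C, 24 h
Reagents that add atoms: tetrabutylammonium acetate, CCCC[N+](CCCC)(CCCC)CCCC.CC(=O)[O-]
Why: Non-acidic SN2 epoxide opening occurs at the secondary C7, because SN2 at the tertiary C8 is impossible. Acetate attacks from the open convex β face (trans-diaxial opening), giving 7β-OAc and the retained 8α-O, which matches the target.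

**Step 5**
Reactants: 5
Product: 6, the tetraol with C11-OH, C1 lactol, 7β-OH, 8α-OH and 10-OTBS
Conditions: DIBAL-H (8 equiv), CH₂Cl₂, −78 → 0 °C, 3 h; Rochelle salt work-up
Reagents that add atoms: none
Why: Hydride reduction converts the vinylogous carbonate ester to the C11 allylic alcohol and cleaves both acetates (the C1 acylal to the lactol, and the C7 acetate). The TBS ether and the tertiary OH survive, and no stereocentre is touched.

**Step 6**
Reactants: 6
Product: 7, the 1,11-di-isovalerate (7-OH, 8-OH and 10-OTBS free)
Conditions: isovaleryl chloride (2.3 equiv), pyridine, cat. DMAP, CH₂Cl₂, −20 → 0 °C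
Reagents that add atoms: isovaleryl chloride, CC(C)CC(=O)Cl
Why: Chemoselective acylation: the primary C11-OH and the lactol C1-OH react before the neopentyl-type secondary C7-OH and the tertiary C8-OH. The lactol equilibrates through its open form and acylates to the anomeric-effect-favoured 1S acylal, which fixes C1 as in the target.

**Step 7**
Reactants: 7
Product: 8, with 7β-OAc added
Conditions: Ac₂O (3 equiv), DMAP, Et₃N, CH₂Cl₂, 0 °C → rt
Reagents that add atoms: Ac₂O, CC(=O)OC(C)=O
Why: DMAP-catalysed acetylation of the remaining secondary C7-OH, while the tertiary C8-OH is inert under these conditions. C7 is not epimerised.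

**Step 8**
Reactants: 8
Product: 9, the target
Conditions: HF·pyridine, THF/pyridine, 0 °C → rt, 12 h
Reagents that add atoms: none
Why: Fluoride cleavage of the primary TBS ether under buffered, mildly acidic conditions leaves the acylal, enol ether and esters intact and limits acetyl migration.

---

**Compound list**

| # | Name | SMILES | Role |
|---|---|---|---|
| 1 | Genipin | COC(=O)C1=CO[C@@H](O)[C@@H]2C(CO)=CC[C@H]12 | starting material |
| 2 | 1-O-Acetyl-10-O-TBS-genipin | COC(=O)C1=CO[C@@H](OC(C)=O)[C@@H]2C(CO[Si](C)(C)C(C)(C)C)=CC[C@H]12 | intermediate |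
| 3 | 7β-Bromo-8α-hydroxy bromohydrin | COC(=O)C1=CO[C@@H](OC(C)=O)[C@@H]2[C@@](O)(CO[Si](C)(C)C(C)(C)C)[C@@H](Br)C[C@H]12 | intermediate |
| 4 | 7α,8α-Epoxide | COC(=O)C1=CO[C@@H](OC(C)=O)[C@@H]2[C@]3(CO[Si](C)(C)C(C)(C)C)O[C@@H]3C[C@H]12 | intermediate |
| 5 | 7β-Acetoxy-8α-hydroxy ester | COC(=O)C1=CO[C@@H](OC(C)=O)[C@@H]2[C@@](O)(CO[Si](C)(C)C(C)(C)C)[C@@H](OC(C)=O)C[C@H]12 | intermediate |
| 6 | Tetraol (C11-OH, C1 lactol, 7β-OH, 8α-OH, 10-OTBS) | OCC1=CO[C@@H](O)[C@@H]2[C@@](O)(CO[Si](C)(C)C(C)(C)C)[C@@H](O)C[C@H]12 | intermediate |
| 7 | 1,11-Di-isovalerate | CC(C)CC(=O)OCC1=CO[C@@H](OC(=O)CC(C)C)[C@@H]2[C@@](O)(CO[Si](C)(C)C(C)(C)C)[C@@H](O)C[C@H]12 | intermediate |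
| 8 | 7-Acetoxy-1,11-di-isovalerate, 10-OTBS | CC(C)CC(=O)OCC1=CO[C@@H](OC(=O)CC(C)C)[C@@H]2[C@@](O)(CO[Si](C)(C)C(C)(C)C)[C@@H](OC(C)=O)C[C@H]12 | intermediate |
| 9 | Target (C₂₂H₃₄O₉) | CC(C)CC(=O)OCC1=CO[C@@H](OC(=O)CC(C)C)[C@@H]2[C@@](O)(CO)[C@@H](OC(C)=O)C[C@H]12 | target |

**Totals:** 8 steps in total, and the longest linear sequence is also 8, counting from genipin.

**Three steps most likely to fail**
1. **Step 2 (bromohydrin face and regiochemistry).** Attack at C7 instead of C8, or bromonium formation on the α face, would give the wrong C8 configuration.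
   Fallback: use a different approach. Convert the C10–OH of a genipin derivative to the selenide and oxidise it, so that a [2,3] (Mislow–Evans) shift gives the 7α-hydroxy-8(10)-ene. Then VO(acac)₂/TBHP epoxidation, directed by the 7α-OH, gives the α-spiro-epoxide. Finally a Mitsunobu reaction with AcOH inverts C7.
2. **Step 4 (SN2 at the hindered C7).** C7 is flanked by the quaternary C8 and the β-CH₂OTBS group, so the acetolysis may be slow or may open at C8.
   Fallback: drop the epoxide. Oxidise bromohydrin 3 to the 7-keto-8α-ol by Kornblum oxidation. Then reduce it with Me₄NBH(OAc)₃, which delivers hydride from the 8α-OH to give the 7β-OH (trans diol), and acetylate C7.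
3. **Step 6 (chemoselective, stereoselective diacylation of the lactol and C11-OH).** Over-acylation at C7 or the wrong C1 anomer would lower the yield.
   Fallback: use a different approach. Acylate C11 alone using a lipase (CAL-B) with vinyl isovalerate, then acylate the lactol separately with isovaleric anhydride, and separate the C1 anomers chromatographically.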